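Amounts first: dusk, spring, summer, dawn and midnight each get 0.30 M of starting material, 0.285 M of reagent and 1.50 M of second substrate and stand for 5.0 d. They differ in how things go in and, for summer, in temperature.

| setting | elm | maple | oak | dusk | spring | summer | dawn | midnight |
|---|---|---|---|---|---|---|---|---|
| starting material | 0.30 M | 0.30 M | 0.30 M | 0.30 M (fed, over 4.0 d) | 0.30 M | 0.30 M (fed, over 4.0 d) | 0.30 M | 0.30 M |
| reagent | 0.285 M | 0.19 M | 0.43 M | 0.285 M | 0.285 M (fed, over 25 h) | 0.285 M | 0.285 M (fed, over 4.0 d) | 0.285 M (in portions, 3, over 4.0 d) |
| second substrate | 1.5 M | 1.5 M | 1.5 M | 1.50 M | 1.50 M | 1.50 M | 1.50 M | 1.50 M |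
| temperature | 55 °C | 70 °C | 55 °C | 70 °C | 70 °C |  | 70 °C | 70 °C |
| remark | run made earlier | run made earlier | run made earlier | all else is in the flask from the start; the feed brings no volume worth counting | all else is in the flask from the start; the feed brings no volume worth counting | the addition at 50 °C, then warmed to 70 °C; the feed brings no volume worth counting | all else is in the flask from the start; the feed brings no volume worth counting | first portion at the start, last at 4.0 d |
| time |  |  |  | 5.0 d | 5.0 d | 5.0 d | 5.0 d | 5.0 d |

| run | time / d | over-reaction product / % | target / % |
|---|---|---|---|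
| elm | 0.500 | 0 | 6.0 |
| elm | 1.67 | 3.3 | 14.5 |
| elm | 2.50 | 4.6 | 16.4 |
| elm | 4.00 | 8.1 | 18.7 |
| elm | 6.00 | 11.5 | 18.6 |
| maple | 0.500 | 0.5 | 8.8 |
| maple | 0.833 | 3.4 | 10.6 |
| maple | 1.67 | 7.2 | 13.1 |
| maple | 3.00 | 9.7 | 14.3 |
| maple | 6.00 | 13.5 | 15.4 |
| oak | 1.04 | 2.4 | 14.8 |
| oak | 1.67 | 5.4 | 18.4 |
| oak | 4.00 | 15.8 | 21.3 |
| oak | 6.00 | 21.7 | 19.6 |
| oak | 12.0 | 29.9 | 18.1 |

(scatter of a reading: 0.5 percentage points)

1. the flask that comes out highest in amount of over-reaction product, in percent of the starting material charged; "all alike" if 1.5 percentage points covers them all (dusk / spring / summer / dawn / midnight / all alike)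
2. amount of over-reaction product at the end, in percent of the starting material charged, dusk
3. amount of over-reaction product at the end, in percent of the starting material charged, spring
4. amount of over-reaction product at the end, in percent of the starting material charged, summer
5. amount of over-reaction product at the end, in percent of the starting material charged, dawn
6. amount of over-reaction product at the end, in percent of the starting material charged, midnight

- what may be going on: starting material + reagent <-> target; second substrate + reagent <-> second product; target <-> isomer of the product; reagent + target -> over-reaction product; 2 second substrate -> homo dimer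

Elm and oak differ in the reagent charge, so they show what reagent is worth. At 4.00 d elm, with c(reagent) 0.285 M, reads 8.1% of over-reaction product, and oak, with 0.43 M, reads 15.8%. The logarithm of the one ratio over that of the other gives 1.62. This is the reagent exponent, the power to which over-reaction product follows the reagent charge between flasks otherwise alike. It is an apparent reaction order in reagent, read at 55 °C from readings with their scatter.

Now two sides argue. The first says the charge counts: the charges match, so the flasks end alike. Its number is my own reckoning. Maple, at 70 °C with 0.19 M of reagent, reads 9.7% at 3.00 d and 13.5% at 6.00 d, so a straight line puts it near 12.2% at 5.0 d. Raising the reagent to 0.285 M with the exponent gives 23.6%, though this carries the exponent from 55 °C to 70 °C unchecked.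

The second side says the manner counts and reads the exponent its own way: since it stands above one, this side takes a lump of reagent to be worth more than the same reagent spread thin, though the exponent was read between charges and not between ways of adding. The forecast takes this side, with “Early reagent with all the starting material present” on top: spring 19%, dawn 17%, midnight 14.5%, dusk 13.5%, summer 6.5%. Its spring figure is lower than my 23.6%.

The flasks give spring 23.1%, dawn 18.6%, dusk 16.7%, midnight 16.5% and summer 10.2%. Spring is highest, as the forecast said, and the spread of 13 percentage points is wider than the margin, so the flasks are not alike. The charge view keeps spring, whose reagent goes in over 25 h: 23.1% against 23.6%.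

    starting material + reagent ⇌ target (K = 74.0 L mol⁻¹, k = 0.0680 L mol⁻¹ h⁻¹, Ea = 69.0 kJ mol⁻¹, ΔH = 23.0 kJ mol⁻¹)
    second substrate + reagent ⇌ second product (K = 15.0 L mol⁻¹, k = 0.00600 L mol⁻¹ h⁻¹, Ea = 80.0 kJ mol⁻¹, ΔH = −40.0 kJ mol⁻¹)
    target ⇌ isomer of the product (K = 0.580, k = 0.0460 h⁻¹, Ea = 118 kJ mol⁻¹, ΔH = −31.0 kJ mol⁻¹)
    reagent + target → over-reaction product (k = 0.170 L mol⁻¹ h⁻¹, Ea = 99.0 kJ mol⁻¹)
    2 second substrate → homo dimer (k = 0.0110 L mol⁻¹ h⁻¹, Ea = 100 kJ mol⁻¹)
    (constants at 70 °C)

Summer has 1.00 d warm after its cold addition, and at the end the half-life of reagent by the forward step to target alone is 2.1 d, longer than that stretch. In summer 37.0% of the reagent charge stands at the end, against 8.89% in spring. Carried to summer, the exponent says that cutting reagent to 0.191 M lowers over-reaction product by 4.9 points, and at that charge summer has moved by 5 points. For summer with 0.17 M of reagent, other charges and time held, the exponent gives 4.42%, and that flask gives 4.30%.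

All runs were computed with made-up constants; scatter was added.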